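All runs are simulated on assumed constants.

| setting | amber | blue | flask |
|---|---|---|---|
| substrate | 1.7 M | 2.5 M | 1.7 M |
| coupling partner | 2.4 M | 1.7 M | 1.70 M |
| free catalyst | 85 mM | 85 mM | 85 mM |
| impurity | 21 mM | 21 mM | 21 mM |
| remark | run made earlier | run made earlier |  |

| run | time / h | product / % | substrate / % |
|---|---|---|---|
| amber | 1.00 | 35 | 59 |
| amber | 2.00 | 65 | 33 |
| amber | 2.50 | 74 | 22 |
| amber | 4.00 | 97 | 1 |
| amber | 6.00 | 97 | 2 |
| amber | 10.0 | 100 | 0 |
| amber | 15.0 | 99 | 0 |
| blue | 1.33 | 27 | 75 |
| blue | 4.00 | 51 | 49 |
| blue | 6.00 | 58 | 37 |
| blue | 10.0 | 65 | 32 |
| blue | 15.0 | 68 | 32 |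

(each reading ± 1.5 percentage points)

- apparent order in coupling partner when 50% of the substrate are converted (percent change of the rate of making product for one percent more coupling partner charged)
- factor on the rate of making product when 50% of the substrate are converted if coupling partner is charged twice over

- the numbers in the tables scatter by 1.5 percentage points (one standard deviation)

In a one-step world whose rate follows the coupling partner left, a charge acts through the fraction left and not through the fraction made. The blue run stalls at 68% of its substrate, which is 1.70 M of product from 1.7 M of coupling partner, so the two react one to one and the coupling partner is the limiting reagent there. Product per hour over coupling partner left reads 0.329 h⁻¹ early in the amber run and 0.310 h⁻¹ early in the blue run.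

In the flask, at 50% conversion, the charge of coupling partner stands to what is left of it as 2.00. This ratio, the leverage, says how many percent the remainder gains for one percent more charge. My own reckoning therefore gives an order near 2.00, and a doubled charge leaves 3.00 times as much. As a test of whether one number is enough, the same ratio is read late in the amber run, between 2.50 h and 4.00 h, and it gives 0.275 h⁻¹. The readings scatter by 1.5 percentage points, so they do not clearly show a fall from the early values.

The forecast gives 1.9 and 2.8, holding the reaction roughly first order in the coupling partner and “close to saturated in substrate”.

The flask gives an order of 1.6 and a factor of 2.28, both lower than the forecast.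

    substrate + free catalyst → catalyst intermediate A (k = 0.130 L mol⁻¹ s⁻¹)
    coupling partner + catalyst intermediate A ⇌ catalyst intermediate B (K = 1.70 L mol⁻¹, k = 0.00170 L mol⁻¹ s⁻¹)
    catalyst intermediate B ⇌ free catalyst + product (K = 26.0 M, k = 0.00970 s⁻¹)
    free catalyst + impurity → spent catalyst (k = 0.400 L mol⁻¹ s⁻¹)

One percent more on the constants of the turning of catalyst intermediate B into free catalyst and product, forward and back together, moves the rate by 0.21 percent. Divided by the leverage, the flask's order is 0.802 per percent on what is left. Carried to the blue run at 4.00 h, with 0.425 M of coupling partner left against 0.850 M in the flask, that power scales the flask's 0.291 M h⁻¹ to 0.167 M h⁻¹, and the blue readings around that time give 0.166 M h⁻¹.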